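**Retrosynthetic overview**

1. The C7 hydroperoxide is installed late by invertive displacement of a (7S)-sulfonate; the (7S)-carbinol comes from the C7 ketone by reagent-controlled reduction, and the ketone from the macrocyclization product.
2. Key disconnection C7–C8: the unit C19H2=C8–C7(O) on the 14-membered carbocycle (an exocyclic methylene next to an oxygenated ring carbon) is the retron of an exo-selective nickel-catalysed reductive coupling of the terminal alkyne C8≡C19 with the aldehyde C7. The alkyne is inert to all alkene oxidations used earlier.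
3. δ-Lactone, C3, C4 and the C11–C12 oxirane come from one double Shi epoxidation of the two (E)-trisubstituted alkenes of an open-chain acid; the C17 carboxylate opens the 3,4-epoxide 6-exo with inversion.
4. The open chain comes from (4R)-limonene oxide (C1 plus nine more carbons): west arm by Johnson–Claisen (C3=C4), east arm by alkyne carboalumination and Negishi coupling (C11=C12, C8≡C19).
5. Order of ring formation: oxirane and δ-lactone first (step 12), 14-membered carbocycle last (step 17).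

Key step: step 17

Remark (convention): locants C1–C20 are cembrane locants: ring C1–C14; C1 carries the propionate unit C15(C16)–C17; C3 = lactone O–CH; C4 = C(C18)(OH); C7 = CH–OOH; C8 = C(=C19H2); C11/C12 = oxirane with C20 on C12; "17,3-olide" = δ-lactone from C17 to O on C3.

Remark (assumption): commercial (+)-limonene oxide is used as its cis/trans mixture (both give 2); the enantiomer of the fructose-derived Shi ketone and the imidazolinium salt DP-IPr·HBF4 (1,3-bis(2,6-diisopropylphenyl)-4,5-diphenyl-4,5-dihydroimidazolium tetrafluoroborate) are taken as available, each otherwise by a short known preparation.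

**Route**

Step 1
Reactants: 1 (4R)-limonene 1,2-oxide
Product: 2 (3R)-6-oxo-3-(prop-1-en-2-yl)heptanal
Conditions: H5IO6 (1.1 equiv), THF–H2O, 0 → 23 °C
Reagents that add atoms: water, O
Why: Acid-promoted opening of the epoxide to the 1,2-diol and periodate glycol cleavage in one pot should open the ring to the keto aldehyde without touching the isopropenyl group or the existing stereocenter, which becomes C1.

Step 2
Reactants: 2 (3R)-6-oxo-3-(prop-1-en-2-yl)heptanal; 3 isopropenylmagnesium bromide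
Product: 4 (5R)-7-hydroxy-8-methyl-5-(prop-1-en-2-yl)non-8-en-2-one (both C7 epimers)
Conditions: 3 (1.05 equiv), THF, −78 °C; aq. NH4Cl
Reagents that add atoms: none
Why: Grignard 1,2-addition should occur selectively at the aldehyde, which is far more electrophilic than the methyl ketone at −78 °C; the new carbinol center (C3) forms as both epimers and is erased in step 3.

Step 3
Reactants: 4 (5R)-7-hydroxy-8-methyl-5-(prop-1-en-2-yl)non-8-en-2-one; 5 triethyl orthoacetate
Product: 6 ethyl (4E,7R)-4-methyl-10-oxo-7-(prop-1-en-2-yl)undec-4-enoate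
Conditions: 5 (6 equiv), EtCO2H (5 mol%), 140 °C, EtOH distilled off; then 1 M HCl–THF, 23 °C
Reagents that add atoms: none
Why: Johnson orthoester Claisen rearrangement through a chair transition state with the C2 substituent equatorial should give the (E)-trisubstituted C3=C4 alkene and add C6–C7 as the ester; the acid wash returns any ketal to the methyl ketone.

Step 4
Reactants: 6 ethyl (4E,7R)-4-methyl-10-oxo-7-(prop-1-en-2-yl)undec-4-enoate
Product: 7 (4E,7R)-4-methyl-7-(prop-1-en-2-yl)undec-4-ene-1,10-diol (both C10 epimers)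
Conditions: LiAlH4, THF, 0 °C; aqueous NaOH work-up
Reagents that add atoms: none
Why: Hydride reduction converts the ester to the C7 primary alcohol and, unavoidably, the ketone to a secondary alcohol whose new center is erased again in step 6.

Step 5
Reactants: 7 (4E,7R)-4-methyl-7-(prop-1-en-2-yl)undec-4-ene-1,10-diol
Product: 8 (5R,7E)-11-[(tert-butyldimethylsilyl)oxy]-8-methyl-5-(prop-1-en-2-yl)undec-7-en-2-ol (both C2 epimers)
Conditions: TBSCl (1.05 equiv), imidazole, CH2Cl2, 0 °C
Reagents that add atoms: tert-butyldimethylsilyl chloride, CC(C)(C)[Si](C)(C)Cl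
Why: Silylation with TBSCl and imidazole is selective for the unhindered primary hydroxyl over the secondary one.

Step 6
Reactants: 8 (5R,7E)-11-[(tert-butyldimethylsilyl)oxy]-8-methyl-5-(prop-1-en-2-yl)undec-7-en-2-ol
Product: 9 (5R,7E)-11-[(tert-butyldimethylsilyl)oxy]-8-methyl-5-(prop-1-en-2-yl)undec-7-en-2-one
Conditions: Dess–Martin periodinane, NaHCO3, CH2Cl2, 23 °C
Reagents that add atoms: none
Why: Dess–Martin oxidation restores the methyl ketone under neutral conditions that leave the alkenes, the silyl ether and C1 untouched.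

Step 7
Reactants: 9 (5R,7E)-11-[(tert-butyldimethylsilyl)oxy]-8-methyl-5-(prop-1-en-2-yl)undec-7-en-2-one
Product: 11 tert-butyldimethyl{[(4E,7R)-4-methyl-7-(prop-1-en-2-yl)undec-4-en-10-yn-1-yl]oxy}silane, via enol phosphate 10 (not isolated)
Conditions: LiN(iPr)2 (1.1 equiv), THF, −78 °C; ClP(O)(OEt)2; LiN(iPr)2 (2.3 equiv), −78 → 23 °C; H2O quench
Reagents that add atoms: diethyl chlorophosphate, CCOP(Cl)(=O)OCC (kept only in intermediate 10)
Why: Kinetic deprotonation on the methyl side, O-phosphorylation and base-induced elimination of the enol phosphate (methyl ketone to terminal alkyne) should give the alkyne whose carbons become C12 and C11.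

Step 8
Reactants: 11 tert-butyldimethyl{[(4E,7R)-4-methyl-7-(prop-1-en-2-yl)undec-4-en-10-yn-1-yl]oxy}silane
Product: 13 tert-butyl{[(4E,7R,10E)-11-iodo-4,10-dimethyl-7-(prop-1-en-2-yl)undeca-4,10-dien-1-yl]oxy}dimethylsilane, via alkenylalane 12 (not isolated)
Conditions: AlMe3 (2.5 equiv), Cp2ZrCl2 (0.25 equiv), CH2Cl2, 0 → 23 °C; then I2, THF, −30 °C
Reagents that add atoms: trimethylaluminium, C[Al](C)C; iodine, II
Why: Zirconium-catalysed syn-carboalumination of the terminal alkyne places the methyl group (C20) on the internal carbon C12 and aluminium on C11, and iodinolysis with retention gives the (E)-iodoalkene; the 1,1-disubstituted and trisubstituted alkenes are inert to these conditions.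

Step 9
Reactants: 13 tert-butyl{[(4E,7R,10E)-11-iodo-4,10-dimethyl-7-(prop-1-en-2-yl)undeca-4,10-dien-1-yl]oxy}dimethylsilane; 14 (4-bromobut-1-yn-1-yl)trimethylsilane
Product: 16 tert-butyldimethyl{[(4E,7R,10E)-4,10-dimethyl-7-(prop-1-en-2-yl)-15-(trimethylsilyl)pentadeca-4,10-dien-14-yn-1-yl]oxy}silane, via organozinc bromide 15 (not isolated)
Conditions: 14, Zn dust, LiCl, THF, 50 °C; then 13, Pd(PPh3)4 (5 mol%), THF, 23 °C
Reagents that add atoms: zinc, [Zn] (kept only in intermediate 15)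
Why: Negishi cross-coupling of the alkenyl iodide with the primary alkylzinc reagent proceeds with retention of the (E) geometry and brings in C10, C9, C8 and C19 as a silyl-capped alkyne.

Step 10
Reactants: 16 tert-butyldimethyl{[(4E,7R,10E)-4,10-dimethyl-7-(prop-1-en-2-yl)-15-(trimethylsilyl)pentadeca-4,10-dien-14-yn-1-yl]oxy}silane
Product: 18 2-[(4E,7R,10E)-1-[(tert-butyldimethylsilyl)oxy]-4,10-dimethyl-15-(trimethylsilyl)pentadeca-4,10-dien-14-yn-7-yl]propan-1-ol (both C15 epimers), via B-alkyl-9-BBN adduct 17 (not isolated)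
Conditions: 9-BBN (1.2 equiv), THF, 0 → 23 °C; then 30% H2O2, aq. NaOAc, 0 → 23 °C
Reagents that add atoms: 9-borabicyclo[3.3.1]nonane, B1C2CCCC1CCC2 (kept only in intermediate 17); hydrogen peroxide, OO
Why: 9-BBN hydroborates the 1,1-disubstituted isopropenyl group much faster than the trisubstituted alkenes or the silylalkyne and puts boron on C17 (anti-Markovnikov), so buffered oxidation gives the primary alcohol; C15 forms as both epimers and is corrected in step 13.

Step 11
Reactants: 18 2-[(4E,7R,10E)-1-[(tert-butyldimethylsilyl)oxy]-4,10-dimethyl-15-(trimethylsilyl)pentadeca-4,10-dien-14-yn-7-yl]propan-1-ol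
Product: 19 2-[(4E,7R,10E)-1-[(tert-butyldimethylsilyl)oxy]-4,10-dimethyl-15-(trimethylsilyl)pentadeca-4,10-dien-14-yn-7-yl]propanoic acid (both C15 epimers)
Conditions: TEMPO (0.2 equiv), PhI(OAc)2 (2.5 equiv), MeCN–H2O (1:1), 23 °C
Reagents that add atoms: water, O
Why: TEMPO/PhI(OAc)2 oxidation in aqueous acetonitrile takes the primary alcohol through the aldehyde hydrate to the carboxylic acid without touching alkenes, alkyne or silyl groups.

Step 12
Reactants: 19 2-[(4E,7R,10E)-1-[(tert-butyldimethylsilyl)oxy]-4,10-dimethyl-15-(trimethylsilyl)pentadeca-4,10-dien-14-yn-7-yl]propanoic acid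
Product: 21 (4R,6R)-6-[(2S)-5-[(tert-butyldimethylsilyl)oxy]-2-hydroxypentan-2-yl]-3-methyl-4-(2-{(2S,3S)-2-methyl-3-[4-(trimethylsilyl)but-3-yn-1-yl]oxiran-2-yl}ethyl)oxan-2-one (both C15 epimers), via bis-epoxy acid 20 (not isolated)
Conditions: enantiomer of the fructose-derived Shi ketone (0.6 equiv), KHSO5 (as Oxone), K2CO3, Bu4NHSO4, aq. Na2B4O7–MeCN–CH2(OMe)2, 0 °C; then NaH2PO4 to pH 6–7, 23 °C
Reagents that add atoms: potassium peroxymonosulfate, [K+].[O-]S(=O)(=O)OO
Why: Shi asymmetric epoxidation with the enantiomeric ketone should attack both (E)-trisubstituted alkenes from the same enantioface (spiro transition state, reagent control) to set C3, C4, C11 and C12 as (S,S) epoxides, and at near-neutral pH the C17 carboxylate opens only the 3,4-epoxide in a 6-exo-tet SN2 attack at the less substituted C3 with inversion (giving 3R, keeping 4S), as 5,6-epoxy acids are known to do, while the 11,12-epoxide is out of reach.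

Step 13
Reactants: 21 hydroxy lactone (both C15 epimers)
Product: 22 (3S,4R,6R)-6-[(2S)-5-[(tert-butyldimethylsilyl)oxy]-2-hydroxypentan-2-yl]-3-methyl-4-(2-{(2S,3S)-2-methyl-3-[4-(trimethylsilyl)but-3-yn-1-yl]oxiran-2-yl}ethyl)oxan-2-one
Conditions: DBU (0.5 equiv), toluene, 60 °C
Reagents that add atoms: none
Why: Base-mediated equilibration of the lactone α-center through its enolate should favor the all-equatorial isomer with the C16 methyl trans to the C1 side chain (15S); the minor epimer can be resubjected.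

Step 14
Reactants: 22 (15S)-hydroxy lactone
Product: 23 (3S,4R,6R)-4-{2-[(2S,3S)-3-(but-3-yn-1-yl)-2-methyloxiran-2-yl]ethyl}-6-[(2S)-2,5-dihydroxypentan-2-yl]-3-methyloxan-2-one
Conditions: Bu4NF (3 equiv), AcOH (3 equiv), THF, 0 → 23 °C
Reagents that add atoms: none
Why: Buffered fluoride cleaves the primary TBS ether and the alkynyl C–Si bond, freeing C7–OH and the terminal alkyne while lactone and epoxide stay intact.

Step 15
Reactants: 23 diol
Product: 24 (3S,4R,6R)-4-{2-[(2S,3S)-3-(but-3-yn-1-yl)-2-methyloxiran-2-yl]ethyl}-3-methyl-6-[(2S)-2,5-bis(triethylsilyloxy)pentan-2-yl]oxan-2-one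
Conditions: Et3SiOTf (2.5 equiv), 2,6-lutidine (4 equiv), CH2Cl2, −78 → −20 °C
Reagents that add atoms: triethylsilyl trifluoromethanesulfonate, CC[Si](CC)(CC)OS(=O)(=O)C(F)(F)F
Why: The silyl triflate with 2,6-lutidine silylates both the primary and the hindered tertiary hydroxyl at low temperature, faster than it can activate the trisubstituted oxirane; the C4 ether prevents lactol formation with C7 in step 17 and participation of the C4 oxygen in step 21.

Step 16
Reactants: 24 bis(triethylsilyl) ether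
Product: 25 (4S)-4-[(2R,4R,5S)-4-{2-[(2S,3S)-3-(but-3-yn-1-yl)-2-methyloxiran-2-yl]ethyl}-5-methyl-6-oxooxan-2-yl]-4-(triethylsilyloxy)pentanal
Conditions: (COCl)2, DMSO, CH2Cl2, −78 °C; 24, −78 → −40 °C; Et3N, → 0 °C
Reagents that add atoms: none
Why: Under Swern conditions a primary triethylsilyl ether is cleaved and oxidized to the aldehyde in one operation, whereas the tertiary triethylsilyl ether is inert.

Step 17
Reactants: 25 seco ynal
Product: 26 (1R,3R,4S,11S,12S,15S)-11,12-epoxy-4,7-bis(triethylsilyloxy)cembr-8(19)-en-17,3-olide (both C7 epimers)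
Conditions: Ni(cod)2 [bis(1,5-cyclooctadiene)nickel] (25 mol%), DP-IPr·HBF4 (25 mol%), KOtBu (25 mol%), Et3SiH (5 equiv), THF, 23 °C, syringe-pump addition of 25 (final 3 mM)
Reagents that add atoms: triethylsilane, CC[SiH](CC)CC
Why: Zerovalent nickel bearing the bulky carbene binds the aldehyde and the terminal alkyne and couples them oxidatively to an oxanickelacyclopentene in which the C7–C8 bond is formed; σ-bond metathesis with Et3SiH and C19–H reductive elimination then release the allylic silyl ether. The closest known reaction is the ligand-controlled nickel-catalysed reductive macrocyclization of terminal ynals, in which large N-heterocyclic carbenes give exocyclic 1,1-disubstituted allylic silyl ethers. The 14-membered carbocycle closes in the exo mode (bond to the internal alkyne carbon C8, methylene C19 left outside the ring); the endo mode would give a 15-membered (E)-allylic ether. C7 is the only new stereocenter and has no reliable control element (the nearest center, C4, is 1,4-related), so both epimers are expected and both are carried on to step 19, which erases C7 before step 20 sets it. The step needs exo regioselectivity, secured by the steric demand of the carbene ligand, and cyclization over oligomerization or alkyne hydrosilylation, secured by slow addition at high dilution. Chemoselectivity is built into 25: the aldehyde is the only reactive carbonyl, no other alkene or alkyne is left, the C4 hydroxyl is silylated so that no lactol forms, and lactone, trisubstituted oxirane and silyl ethers are inert to the catalyst.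

Step 18
Reactants: 26 macrocyclic bis(triethylsilyl) ether
Product: 27 (1R,3R,4S,11S,12S,15S)-11,12-epoxy-7-hydroxy-4-(triethylsilyloxy)cembr-8(19)-en-17,3-olide (both C7 epimers)
Conditions: Bu4NF (1.1 equiv), AcOH (1.1 equiv), THF, −20 → 0 °C
Reagents that add atoms: none
Why: Fluoride at low temperature removes the accessible secondary allylic silyl ether much faster than the tertiary one on the quaternary C4 center.

Step 19
Reactants: 27 allylic alcohol (both C7 epimers)
Product: 28 (1R,3R,4S,11S,12S,15S)-11,12-epoxy-7-oxo-4-(triethylsilyloxy)cembr-8(19)-en-17,3-olide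
Conditions: Dess–Martin periodinane, NaHCO3, CH2Cl2, 0 °C
Reagents that add atoms: none
Why: Dess–Martin oxidation converts both C7 epimers into the same α-methylene ketone, so the outcome of step 17 at C7 does not matter.

Step 20
Reactants: 28 α-methylene ketone
Product: 29 (1R,3R,4S,7S,11S,12S,15S)-11,12-epoxy-7-hydroxy-4-(triethylsilyloxy)cembr-8(19)-en-17,3-olide
Conditions: (R)-2-butyl-CBS oxazaborolidine (0.3 equiv), catecholborane (1.5 equiv), toluene, −78 °C
Reagents that add atoms: none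
Why: Corey–Bakshi–Shibata reduction: with the (R)-oxazaborolidine the α-branched alkenyl group (C8) acts as the large and the C6 methylene as the small substituent, so hydride is delivered to the face that gives the (7S) alcohol, and catecholborane at −78 °C leaves alkene, lactone and epoxide alone.

Step 21
Reactants: 29 (7S)-allylic alcohol
Product: 31 (1R,3R,4S,7R,11S,12S,15S)-11,12-epoxy-7-hydroperoxy-4-(triethylsilyloxy)cembr-8(19)-en-17,3-olide, via C7 mesylate 30 (not isolated)
Conditions: Ms2O (1.5 equiv), Et3N, CH2Cl2, −40 °C; then 50% aq. H2O2 (30 equiv), CsOH·H2O (2 equiv), THF, 0 °C; NaH2PO4 work-up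
Reagents that add atoms: methanesulfonic anhydride, CS(=O)(=O)OS(C)(=O)=O (kept only in intermediate 30); hydrogen peroxide, OO
Why: The secondary allylic mesylate is displaced by hydroperoxide anion in an SN2 reaction with inversion (7S to 7R), the classical preparation of secondary alkyl hydroperoxides from sulfonates; the C4 silyl ether blocks transannular ether formation, and a lactone that is perhydrolysed re-closes on the mildly acidic work-up.

Step 22
Reactants: 31 silylated hydroperoxide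
Product: 32 (1R,3R,4S,7R,11S,12S,15S)-11,12-epoxy-7-hydroperoxy-4-hydroxycembr-8(19)-en-17,3-olide
Conditions: Bu4NF (2 equiv), AcOH (2 equiv), THF, 23 °C
Reagents that add atoms: none
Why: Buffered fluoride removes the tertiary triethylsilyl ether under conditions that the hydroperoxide, epoxide and lactone should tolerate, giving the target.

**Compound list**

1 | (4R)-limonene 1,2-oxide (cis/trans mixture) | CC12CC[C@H](CC1O2)C(C)=C | starting material
2 | (3R)-6-oxo-3-(prop-1-en-2-yl)heptanal | CC(=O)CC[C@H](CC=O)C(C)=C | intermediate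
3 | isopropenylmagnesium bromide | CC(=C)[Mg]Br | starting material
4 | (5R)-7-hydroxy-8-methyl-5-(prop-1-en-2-yl)non-8-en-2-one (C7 epimers) | CC(=O)CC[C@H](CC(O)C(C)=C)C(C)=C | intermediate
5 | triethyl orthoacetate | CC(OCC)(OCC)OCC | starting material
6 | ethyl (4E,7R)-4-methyl-10-oxo-7-(prop-1-en-2-yl)undec-4-enoate | CCOC(=O)CC/C(C)=C/C[C@@H](CCC(C)=O)C(C)=C | intermediate
7 | (4E,7R)-4-methyl-7-(prop-1-en-2-yl)undec-4-ene-1,10-diol (C10 epimers) | OCCC/C(C)=C/C[C@@H](CCC(C)O)C(C)=C | intermediate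
8 | (5R,7E)-11-[(tert-butyldimethylsilyl)oxy]-8-methyl-5-(prop-1-en-2-yl)undec-7-en-2-ol (C2 epimers) | CC(C)(C)[Si](C)(C)OCCC/C(C)=C/C[C@@H](CCC(C)O)C(C)=C | intermediate
9 | (5R,7E)-11-[(tert-butyldimethylsilyl)oxy]-8-methyl-5-(prop-1-en-2-yl)undec-7-en-2-one | CC(C)(C)[Si](C)(C)OCCC/C(C)=C/C[C@@H](CCC(C)=O)C(C)=C | intermediate
10 | diethyl (5R,7E)-11-[(tert-butyldimethylsilyl)oxy]-8-methyl-5-(prop-1-en-2-yl)undeca-1,7-dien-2-yl phosphate | CC(C)(C)[Si](C)(C)OCCC/C(C)=C/C[C@@H](CCC(=C)OP(=O)(OCC)OCC)C(C)=C | intermediate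
11 | tert-butyldimethyl{[(4E,7R)-4-methyl-7-(prop-1-en-2-yl)undec-4-en-10-yn-1-yl]oxy}silane | CC(C)(C)[Si](C)(C)OCCC/C(C)=C/C[C@@H](CCC#C)C(C)=C | intermediate
12 | [(1E,5R,7E)-11-[(tert-butyldimethylsilyl)oxy]-2,8-dimethyl-5-(prop-1-en-2-yl)undeca-1,7-dien-1-yl]dimethylalumane | CC(C)(C)[Si](C)(C)OCCC/C(C)=C/C[C@@H](CC/C(C)=C/[Al](C)C)C(C)=C | intermediate
13 | tert-butyl{[(4E,7R,10E)-11-iodo-4,10-dimethyl-7-(prop-1-en-2-yl)undeca-4,10-dien-1-yl]oxy}dimethylsilane | CC(C)(C)[Si](C)(C)OCCC/C(C)=C/C[C@@H](CC/C(C)=C/I)C(C)=C | intermediate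
14 | (4-bromobut-1-yn-1-yl)trimethylsilane | C[Si](C)(C)C#CCCBr | starting material
15 | [4-(trimethylsilyl)but-3-yn-1-yl]zinc bromide | C[Si](C)(C)C#CCC[Zn]Br | intermediate
16 | tert-butyldimethyl{[(4E,7R,10E)-4,10-dimethyl-7-(prop-1-en-2-yl)-15-(trimethylsilyl)pentadeca-4,10-dien-14-yn-1-yl]oxy}silane | CC(C)(C)[Si](C)(C)OCCC/C(C)=C/C[C@@H](CC/C(C)=C/CCC#C[Si](C)(C)C)C(C)=C | intermediate
17 | 9-{2-[(4E,7R,10E)-1-[(tert-butyldimethylsilyl)oxy]-4,10-dimethyl-15-(trimethylsilyl)pentadeca-4,10-dien-14-yn-7-yl]propyl}-9-borabicyclo[3.3.1]nonane (C15 epimers) | CC(C)(C)[Si](C)(C)OCCC/C(C)=C/C[C@@H](CC/C(C)=C/CCC#C[Si](C)(C)C)C(C)CB1C2CCCC1CCC2 | intermediate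
18 | 2-[(4E,7R,10E)-1-[(tert-butyldimethylsilyl)oxy]-4,10-dimethyl-15-(trimethylsilyl)pentadeca-4,10-dien-14-yn-7-yl]propan-1-ol (C15 epimers) | CC(C)(C)[Si](C)(C)OCCC/C(C)=C/C[C@@H](CC/C(C)=C/CCC#C[Si](C)(C)C)C(C)CO | intermediate
19 | 2-[(4E,7R,10E)-1-[(tert-butyldimethylsilyl)oxy]-4,10-dimethyl-15-(trimethylsilyl)pentadeca-4,10-dien-14-yn-7-yl]propanoic acid (C15 epimers) | CC(C)(C)[Si](C)(C)OCCC/C(C)=C/C[C@@H](CC/C(C)=C/CCC#C[Si](C)(C)C)C(C)C(=O)O | intermediate
20 | 2-[(2R)-1-[(2S,3S)-3-{3-[(tert-butyldimethylsilyl)oxy]propyl}-3-methyloxiran-2-yl]-4-{(2S,3S)-2-methyl-3-[4-(trimethylsilyl)but-3-yn-1-yl]oxiran-2-yl}butan-2-yl]propanoic acid (C15 epimers) | CC(C)(C)[Si](C)(C)OCCC[C@]1(C)O[C@H]1C[C@@H](CC[C@]2(C)O[C@H]2CCC#C[Si](C)(C)C)C(C)C(=O)O | intermediate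
21 | (4R,6R)-6-[(2S)-5-[(tert-butyldimethylsilyl)oxy]-2-hydroxypentan-2-yl]-3-methyl-4-(2-{(2S,3S)-2-methyl-3-[4-(trimethylsilyl)but-3-yn-1-yl]oxiran-2-yl}ethyl)oxan-2-one (C15 epimers) | CC(C)(C)[Si](C)(C)OCCC[C@](C)(O)[C@H]1C[C@@H](CC[C@]2(C)O[C@H]2CCC#C[Si](C)(C)C)C(C)C(=O)O1 | intermediate
22 | (3S,4R,6R)-6-[(2S)-5-[(tert-butyldimethylsilyl)oxy]-2-hydroxypentan-2-yl]-3-methyl-4-(2-{(2S,3S)-2-methyl-3-[4-(trimethylsilyl)but-3-yn-1-yl]oxiran-2-yl}ethyl)oxan-2-one | CC(C)(C)[Si](C)(C)OCCC[C@](C)(O)[C@H]1C[C@@H](CC[C@]2(C)O[C@H]2CCC#C[Si](C)(C)C)[C@H](C)C(=O)O1 | intermediate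
23 | (3S,4R,6R)-4-{2-[(2S,3S)-3-(but-3-yn-1-yl)-2-methyloxiran-2-yl]ethyl}-6-[(2S)-2,5-dihydroxypentan-2-yl]-3-methyloxan-2-one | OCCC[C@](C)(O)[C@H]1C[C@@H](CC[C@]2(C)O[C@H]2CCC#C)[C@H](C)C(=O)O1 | intermediate
24 | (3S,4R,6R)-4-{2-[(2S,3S)-3-(but-3-yn-1-yl)-2-methyloxiran-2-yl]ethyl}-3-methyl-6-[(2S)-2,5-bis(triethylsilyloxy)pentan-2-yl]oxan-2-one | CC[Si](CC)(CC)OCCC[C@](C)(O[Si](CC)(CC)CC)[C@H]1C[C@@H](CC[C@]2(C)O[C@H]2CCC#C)[C@H](C)C(=O)O1 | intermediate
25 | (4S)-4-[(2R,4R,5S)-4-{2-[(2S,3S)-3-(but-3-yn-1-yl)-2-methyloxiran-2-yl]ethyl}-5-methyl-6-oxooxan-2-yl]-4-(triethylsilyloxy)pentanal | O=CCC[C@](C)(O[Si](CC)(CC)CC)[C@H]1C[C@@H](CC[C@]2(C)O[C@H]2CCC#C)[C@H](C)C(=O)O1 | intermediate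
26 | (1R,3R,4S,11S,12S,15S)-11,12-epoxy-4,7-bis(triethylsilyloxy)cembr-8(19)-en-17,3-olide (C7 epimers) | C=C1CC[C@@H]2O[C@@]2(C)CC[C@@H]2C[C@@H](OC(=O)[C@H]2C)[C@@](C)(O[Si](CC)(CC)CC)CCC1O[Si](CC)(CC)CC | intermediate
27 | (1R,3R,4S,11S,12S,15S)-11,12-epoxy-7-hydroxy-4-(triethylsilyloxy)cembr-8(19)-en-17,3-olide (C7 epimers) | C=C1CC[C@@H]2O[C@@]2(C)CC[C@@H]2C[C@@H](OC(=O)[C@H]2C)[C@@](C)(O[Si](CC)(CC)CC)CCC1O | intermediate
28 | (1R,3R,4S,11S,12S,15S)-11,12-epoxy-7-oxo-4-(triethylsilyloxy)cembr-8(19)-en-17,3-olide | C=C1CC[C@@H]2O[C@@]2(C)CC[C@@H]2C[C@@H](OC(=O)[C@H]2C)[C@@](C)(O[Si](CC)(CC)CC)CCC1=O | intermediate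
29 | (1R,3R,4S,7S,11S,12S,15S)-11,12-epoxy-7-hydroxy-4-(triethylsilyloxy)cembr-8(19)-en-17,3-olide | C=C1CC[C@@H]2O[C@@]2(C)CC[C@@H]2C[C@@H](OC(=O)[C@H]2C)[C@@](C)(O[Si](CC)(CC)CC)CC[C@@H]1O | intermediate
30 | (1R,3R,4S,7S,11S,12S,15S)-11,12-epoxy-7-(methanesulfonyloxy)-4-(triethylsilyloxy)cembr-8(19)-en-17,3-olide | C=C1CC[C@@H]2O[C@@]2(C)CC[C@@H]2C[C@@H](OC(=O)[C@H]2C)[C@@](C)(O[Si](CC)(CC)CC)CC[C@@H]1OS(C)(=O)=O | intermediate
31 | (1R,3R,4S,7R,11S,12S,15S)-11,12-epoxy-7-hydroperoxy-4-(triethylsilyloxy)cembr-8(19)-en-17,3-olide | C=C1CC[C@@H]2O[C@@]2(C)CC[C@@H]2C[C@@H](OC(=O)[C@H]2C)[C@@](C)(O[Si](CC)(CC)CC)CC[C@H]1OO | intermediate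
32 | (1R,3R,4S,7R,11S,12S,15S)-11,12-epoxy-7-hydroperoxy-4-hydroxycembr-8(19)-en-17,3-olide | C=C1CC[C@@H]2O[C@@]2(C)CC[C@@H]2C[C@@H](OC(=O)[C@H]2C)[C@@](C)(O)CC[C@H]1OO | target

**Step count and risks**

Total step count: 22. Longest linear sequence: 22 steps (1 to 32); compounds 3, 5 and 14 enter as purchased reagents.

Steps most likely to fail:

1. Step 21. What may go wrong: the secondary allylic mesylate ionizes or is attacked at C19 (allylic transposition), so the displacement loses its stereochemical integrity, or the base decomposes the product. Fallback, an ene route that needs no substitution at C7: it sets out from 27 (either C7 epimer) and comes back at 31, so that steps 19 to 21 are not needed. 27 is treated with 2-nitrobenzenesulfonylhydrazide, PPh3 and diethyl azodicarboxylate (Mitsunobu reaction, THF, −30 °C) to give the N-allyl-N-sulfonylhydrazine F1; on warming this loses 2-nitrobenzenesulfinic acid to the allylic diazene F2, which expels dinitrogen by a retro-ene shift to give the (7E)-C7=C8 alkene F3 (reductive 1,3-transposition). Sensitized photooxygenation of F3 (O2, tetraphenylporphyrin, visible light, CH2Cl2, 0 °C; Schenck ene reaction, hydrogen taken from C19, oxygen delivered to C7 on the outer face of the ring) should give 31, to be separated from the C8-hydroperoxy regioisomer.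

2. Step 17. What may go wrong: closure in the endo mode to the 15-membered ring, hydrosilylation of the alkyne, or oligomerization instead of cyclization. Fallback, a Nozaki–Hiyama–Kishi closure of the same bond: it sets out from 24 and comes back at 27. Ruthenium-catalysed Markovnikov hydrosilylation of 24 ([Cp*Ru(MeCN)3]PF6, Et3SiH, CH2Cl2, 0 °C) gives the 2-silylalkene F4; iododesilylation (N-iodosuccinimide, 2,6-lutidine, (CF3)2CHOH–CH2Cl2, 0 °C) gives the 2-iodoalk-1-ene F5; oxidation as in step 16 gives the iodo aldehyde F6; and CrCl2 (divalent chromium, excess) with NiCl2 (1 mol%) in DMSO–THF at 23 °C under high dilution closes the C7–C8 bond to give 27 directly.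

3. Step 20. What may go wrong: poor facial selectivity in the reduction of the macrocyclic α-methylene ketone, whose two carbonyl substituents are both ring chains. Fallback, correction by inversion instead of oxidation and reduction: it sets out from 27 and comes back at 29, so that steps 19 and 20 are not needed. The C7 epimers of 27 are separated; the (7S) epimer is 29; the (7R) epimer is inverted by a Mitsunobu reaction with chloroacetic acid (PPh3, diisopropyl azodicarboxylate, toluene, 0 °C) to the (7S)-chloroacetate F7, which K2CO3 in MeOH at 0 °C cleaves to 29.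

Further compounds
F1 | step 21 | (1R,3R,4S,11S,12S,15S)-11,12-epoxy-7-[1-(2-nitrobenzenesulfonyl)hydrazinyl]-4-(triethylsilyloxy)cembr-8(19)-en-17,3-olide (C7 epimers) | C=C1CC[C@@H]2O[C@@]2(C)CC[C@@H]2C[C@@H](OC(=O)[C@H]2C)[C@@](C)(O[Si](CC)(CC)CC)CCC1N(N)S(=O)(=O)c1ccccc1[N+](=O)[O-]
F2 | step 21 | (1R,3R,4S,11S,12S,15S)-7-diazenyl-11,12-epoxy-4-(triethylsilyloxy)cembr-8(19)-en-17,3-olide (C7 epimers) | C=C1CC[C@@H]2O[C@@]2(C)CC[C@@H]2C[C@@H](OC(=O)[C@H]2C)[C@@](C)(O[Si](CC)(CC)CC)CCC1N=N
F3 | step 21 | (1R,3R,4S,7E,11S,12S,15S)-11,12-epoxy-4-(triethylsilyloxy)cembr-7-en-17,3-olide | C/C1=C\CC[C@](C)(O[Si](CC)(CC)CC)[C@H]2C[C@@H](CC[C@]3(C)O[C@H]3CC1)[C@H](C)C(=O)O2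
F4 | step 17 | (3S,4R,6R)-3-methyl-4-(2-{(2S,3S)-2-methyl-3-[3-(triethylsilyl)but-3-en-1-yl]oxiran-2-yl}ethyl)-6-[(2S)-2,5-bis(triethylsilyloxy)pentan-2-yl]oxan-2-one | CC[Si](CC)(CC)OCCC[C@](C)(O[Si](CC)(CC)CC)[C@H]1C[C@@H](CC[C@]2(C)O[C@H]2CCC(=C)[Si](CC)(CC)CC)[C@H](C)C(=O)O1
F5 | step 17 | (3S,4R,6R)-4-{2-[(2S,3S)-3-(3-iodobut-3-en-1-yl)-2-methyloxiran-2-yl]ethyl}-3-methyl-6-[(2S)-2,5-bis(triethylsilyloxy)pentan-2-yl]oxan-2-one | CC[Si](CC)(CC)OCCC[C@](C)(O[Si](CC)(CC)CC)[C@H]1C[C@@H](CC[C@]2(C)O[C@H]2CCC(I)=C)[C@H](C)C(=O)O1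
F6 | step 17 | (4S)-4-[(2R,4R,5S)-4-{2-[(2S,3S)-3-(3-iodobut-3-en-1-yl)-2-methyloxiran-2-yl]ethyl}-5-methyl-6-oxooxan-2-yl]-4-(triethylsilyloxy)pentanal | O=CCC[C@](C)(O[Si](CC)(CC)CC)[C@H]1C[C@@H](CC[C@]2(C)O[C@H]2CCC(I)=C)[C@H](C)C(=O)O1
F7 | step 20 | (1R,3R,4S,7S,11S,12S,15S)-7-(chloroacetoxy)-11,12-epoxy-4-(triethylsilyloxy)cembr-8(19)-en-17,3-olide | C=C1CC[C@@H]2O[C@@]2(C)CC[C@@H]2C[C@@H](OC(=O)[C@H]2C)[C@@](C)(O[Si](CC)(CC)CC)CC[C@@H]1OC(=O)CCl
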